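**Route overview**

- Retrosynthesis: ring C of serpyllin is opened at C4–C4a to a β-aryloxycinnamic acid. That acid is cut at O1–C2 into a ring A phenol and an arylpropiolate, and the propiolate at C2–C1' into an aryl iodide and ethyl propiolate. The C5 oxygen is traced back to a formyl group.
- Forward: rings A and B are bought as benzenes. Ring B is iodinated and alkynylated, the ring A phenol adds to the ynoate, the formyl group is oxidised to the C5 oxygen, both esters are hydrolysed, and ring C is closed last by intramolecular Friedel–Crafts acylation.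
- Enabling feature: in ring A, C4a is the only unsubstituted carbon ortho to O1, because C8 carries a methoxy. C4a is also ortho to the C5 hydroxyl and para to the C7 methoxy, so the acyl carbon tethered through O1–C2=C3 can only bond there, which gives the 5,7,8 pattern.
- Stereochemistry: the target has no stereocentre. The only stereo element on the way is the C2=C3 geometry of the open-chain intermediates, which is set by anti addition and equilibrated by the acid of the last step.

Key step: step 6

Remark: compounds 6 to 9 are drawn as the Z isomers (aryloxy group cis to the carbonyl group). Any E isomer formed in step 3 would be carried along, since the acid of step 6 should interconvert the two.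

**Step 1**
Reactants: 1 1,2,3-trimethoxybenzene
Product: 2 1-iodo-2,3,4-trimethoxybenzene
Conditions: NIS (1.05 equiv), TFA (cat.), MeCN, rt
Reagents that add atoms: N-iodosuccinimide, O=C1CCC(=O)N1I
Why: Electrophilic aromatic iodination (NIS activated by catalytic acid) should go to C4, which is ortho to one methoxy and para to another, whereas C5 is para only to the central methoxy that is twisted out of conjugation; one equivalent of NIS keeps it at monoiodination.

**Step 2**
Reactants: 2 1-iodo-2,3,4-trimethoxybenzene; 3 ethyl propiolate
Product: 4 ethyl 3-(2,3,4-trimethoxyphenyl)prop-2-ynoate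
Conditions: PdCl2(PPh3)2 (3 mol %), CuI (6 mol %), K2CO3 (2 equiv), THF, 65 °C, 3 added in portions
Reagents that add atoms: none
Why: Sonogashira coupling, in which zerovalent palladium formed from PdCl2(PPh3)2 inserts into the C–I bond, the copper acetylide made from 3 with CuI and carbonate transmetalates and reductive elimination gives the arylpropiolate; the heterogeneous carbonate base is chosen because an amine base would add to the propiolate.

**Step 3**
Reactants: 4 ethyl 3-(2,3,4-trimethoxyphenyl)prop-2-ynoate; 5 3-hydroxy-4,5-dimethoxybenzaldehyde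
Product: 6 ethyl (Z)-3-(5-formyl-2,3-dimethoxyphenoxy)-3-(2,3,4-trimethoxyphenyl)prop-2-enoate
Conditions: K2CO3 (0.5 equiv), DMF, 80 °C
Reagents that add atoms: none
Why: Oxa-Michael (conjugate) addition, in which the phenoxide of 5 attacks the β-carbon of ynoate 4 and forms the O1–C2 bond; protonation of the resulting allenolate anti to the new C–O bond should favour the Z enol ether, and the formyl group, meta to the phenoxide oxygen and unable to enolise, is expected to stay intact.

**Step 4**
Reactants: 6 ethyl (Z)-3-(5-formyl-2,3-dimethoxyphenoxy)-3-(2,3,4-trimethoxyphenyl)prop-2-enoate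
Product: 7 ethyl (Z)-3-[5-(formyloxy)-2,3-dimethoxyphenoxy]-3-(2,3,4-trimethoxyphenyl)prop-2-enoate
Conditions: mCPBA (1.3 equiv), CH2Cl2, 0 °C to rt; cold aq. Na2S2O3/NaHCO3 wash, crude product used directly
Reagents that add atoms: mCPBA (3-chloroperoxybenzoic acid), OOC(=O)c1cccc(Cl)c1
Why: Baeyer–Villiger oxidation, in which the peracid adds to the formyl group and the oxygen-rich aryl group migrates to oxygen as it does in 3,4,5-trioxygenated benzaldehydes, giving the aryl formate; the C2=C3 alkene is a vinylogous carbonate whose ether oxygen is also conjugated to ring A and should be too electron-poor to be epoxidised at this temperature.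

**Step 5**
Reactants: 7 ethyl (Z)-3-[5-(formyloxy)-2,3-dimethoxyphenoxy]-3-(2,3,4-trimethoxyphenyl)prop-2-enoate
Product: 8 (Z)-3-(5-hydroxy-2,3-dimethoxyphenoxy)-3-(2,3,4-trimethoxyphenyl)prop-2-enoic acid
Conditions: LiOH·H2O (5 equiv), THF/H2O 3:1, argon, rt to 40 °C; then 1 M HCl to pH 2–3 at 0 °C
Reagents that add atoms: lithium hydroxide, [Li+].[OH-]
Why: Saponification (acyl substitution by hydroxide) should cleave the very labile aryl formate and the ethyl ester in one operation; alcohol cosolvents are left out so that no alkoxide can exchange the aryloxy group by addition–elimination at C2, and the carboxylate, once formed, shields the enol ether from further nucleophilic attack.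

**Step 6**
Reactants: 8 (Z)-3-(5-hydroxy-2,3-dimethoxyphenoxy)-3-(2,3,4-trimethoxyphenyl)prop-2-enoic acid
Product: 10 serpyllin, via mixed carboxylic methanesulfonic anhydride 9 (not isolated)
Conditions: P2O5/MeSO3H (1:10 w/w), rt to 45 °C; then ice-water
Reagents that add atoms: none
Why: The dehydrating acid should convert the carboxyl group into mixed anhydride 9 and from it the acylium ion, which attacks C4a of ring A, and loss of the proton restores the arene and completes the pyranone (intramolecular Friedel–Crafts acylation, a cyclodehydration). The closest known reaction type is the acid-mediated ring closure of β-aryloxycinnamic and β-aryloxyacrylic acids to flavones and chromones, and free phenols are C-acylated in such media in xanthone syntheses. Ring C closes in a 6-exo-dig mode with respect to the acylium C≡O (6-exo-trig if the anhydride itself is the electrophile), and no stereocentre is formed. The step needs site selectivity for C4a, which the substrate secures: C4a is the only free carbon ortho to O1 because C8 carries a methoxy, it is activated by O1 and the C5 hydroxyl (both ortho) and by the C7 methoxy (para), closure onto ring B would need a five-membered indenone at a less activated carbon, and the meta hydroxyl cannot reach the acyl carbon within the molecule. Reversible protonation at C3 gives a cation stabilised by O1 and ring B with free rotation about C2–C3, so any E isomer should drain through the Z form that cyclises. The product carbonyl is hydrogen bonded to the C5 hydroxyl, and the mild, anhydrous conditions should limit decarboxylation and Wessely–Moser-type ring opening, so the target is expected without any deprotection.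

**Compound list**

1 | 1,2,3-trimethoxybenzene | COc1cccc(OC)c1OC | starting material
2 | 1-iodo-2,3,4-trimethoxybenzene | COc1ccc(I)c(OC)c1OC | intermediate
3 | ethyl propiolate (ethyl prop-2-ynoate) | C#CC(=O)OCC | starting material
4 | ethyl 3-(2,3,4-trimethoxyphenyl)prop-2-ynoate | CCOC(=O)C#Cc1ccc(OC)c(OC)c1OC | intermediate
5 | 3-hydroxy-4,5-dimethoxybenzaldehyde | O=Cc1cc(O)c(OC)c(OC)c1 | starting material
6 | ethyl (Z)-3-(5-formyl-2,3-dimethoxyphenoxy)-3-(2,3,4-trimethoxyphenyl)prop-2-enoate | CCOC(=O)/C=C(\Oc1cc(C=O)cc(OC)c1OC)c1ccc(OC)c(OC)c1OC | intermediate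
7 | ethyl (Z)-3-[5-(formyloxy)-2,3-dimethoxyphenoxy]-3-(2,3,4-trimethoxyphenyl)prop-2-enoate | CCOC(=O)/C=C(\Oc1cc(OC=O)cc(OC)c1OC)c1ccc(OC)c(OC)c1OC | intermediate
8 | (Z)-3-(5-hydroxy-2,3-dimethoxyphenoxy)-3-(2,3,4-trimethoxyphenyl)prop-2-enoic acid | OC(=O)/C=C(\Oc1cc(O)cc(OC)c1OC)c1ccc(OC)c(OC)c1OC | intermediate
9 | mixed carboxylic methanesulfonic anhydride of 8 (formed in the flask, not isolated) | CS(=O)(=O)OC(=O)/C=C(\Oc1cc(O)cc(OC)c1OC)c1ccc(OC)c(OC)c1OC | intermediate
10 | serpyllin, 5-hydroxy-7,8-dimethoxy-2-(2,3,4-trimethoxyphenyl)-4H-chromen-4-one | COc1ccc(-c2cc(=O)c3c(O)cc(OC)c(OC)c3o2)c(OC)c1OC | target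

**Step count**

Total step count: 6. Longest linear sequence: 6 steps (1 → 2 → 4 → 6 → 7 → 8 → 10).

**Steps most likely to fail**

Step 4 (Baeyer–Villiger oxidation). The peracid may oxidise the C2=C3 enol ether or the electron-rich rings faster than the aldehyde rearranges, or hydrogen may migrate in place of the aryl group so that the oxidation ends at the carboxylic acid level. The fallback installs the ring A oxygen before the alkene exists; it sets out from 5 and returns to the route at 8. Aldehyde 5 would be benzylated (BnBr, K2CO3, DMF) to 3-(benzyloxy)-4,5-dimethoxybenzaldehyde F1. Baeyer–Villiger oxidation (mCPBA, CH2Cl2) would give 3-(benzyloxy)-4,5-dimethoxyphenyl formate F2, and methanolysis (K2CO3, MeOH) would free 3-(benzyloxy)-4,5-dimethoxyphenol F3. Sulfonylation (TsCl, Et3N, cat. DMAP, CH2Cl2) would give 3-(benzyloxy)-4,5-dimethoxyphenyl 4-methylbenzenesulfonate F4, and hydrogenolysis (H2, Pd/C, EtOAc) would unmask 3-hydroxy-4,5-dimethoxyphenyl 4-methylbenzenesulfonate F5. Its phenol would add to ynoate 4 under the conditions of step 3 to give ethyl (Z)-3-[2,3-dimethoxy-5-(tosyloxy)phenoxy]-3-(2,3,4-trimethoxyphenyl)prop-2-enoate F6. KOH in aqueous dioxane (rt, then 90 °C) followed by acidification would cleave the ethyl ester and the aryl sulfonate together and deliver 8.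

Step 6 (ring closure). Protonation at C3 may lead to loss of CO2 or cleavage of the enol ether before acylation, or the free phenol may be esterified or sulfonylated between molecules, so that the closure stalls. The fallback closes the same bond on a capped substrate through a discrete acid chloride under aprotic Lewis acid conditions; it sets out from 8 and returns at 10. Acid 8 would be methylated on both the phenol and the carboxyl group (MeI, K2CO3, DMF) to methyl (Z)-3-(2,3,5-trimethoxyphenoxy)-3-(2,3,4-trimethoxyphenyl)prop-2-enoate F7. Saponification (LiOH, THF/H2O) would give (Z)-3-(2,3,5-trimethoxyphenoxy)-3-(2,3,4-trimethoxyphenyl)prop-2-enoic acid F8. Oxalyl chloride with catalytic DMF in CH2Cl2 would convert it to (Z)-3-(2,3,5-trimethoxyphenoxy)-3-(2,3,4-trimethoxyphenyl)prop-2-enoyl chloride F9, which SnCl4 (CH2Cl2, −20 °C to rt) should close to 5,7,8-trimethoxy-2-(2,3,4-trimethoxyphenyl)-4H-chromen-4-one F10. BCl3 (CH2Cl2, −78 to 0 °C) would then cleave only the C5 methyl ether, the one whose oxygen chelates boron together with the C4 carbonyl, to give 10.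

Step 3 (oxa-Michael addition). A phenoxide with an ortho methoxy may add only slowly to an ynoate deactivated and shielded by the electron-rich, ortho-substituted aryl group, and at the temperature then needed the aldehyde or the ynoate may degrade under base. The fallback replaces conjugate addition by a copper-catalysed C–O coupling; it sets out from 4 and returns at 6. Hydroiodination of 4 (NaI, AcOH, 100 °C, anti addition) would give ethyl (Z)-3-iodo-3-(2,3,4-trimethoxyphenyl)prop-2-enoate F11. Ullmann-type O-vinylation of phenol 5 (CuI, N,N-dimethylglycine, Cs2CO3, dioxane, 90 °C) should then form the O1–C2 bond with retention of the alkene geometry and give 6.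

**Further compounds**

F1 | step 4 | 3-(benzyloxy)-4,5-dimethoxybenzaldehyde | O=Cc1cc(OCc2ccccc2)c(OC)c(OC)c1
F2 | step 4 | 3-(benzyloxy)-4,5-dimethoxyphenyl formate | O=COc1cc(OCc2ccccc2)c(OC)c(OC)c1
F3 | step 4 | 3-(benzyloxy)-4,5-dimethoxyphenol | Oc1cc(OCc2ccccc2)c(OC)c(OC)c1
F4 | step 4 | 3-(benzyloxy)-4,5-dimethoxyphenyl 4-methylbenzenesulfonate | Cc1ccc(cc1)S(=O)(=O)Oc1cc(OCc2ccccc2)c(OC)c(OC)c1
F5 | step 4 | 3-hydroxy-4,5-dimethoxyphenyl 4-methylbenzenesulfonate | Cc1ccc(cc1)S(=O)(=O)Oc1cc(O)c(OC)c(OC)c1
F6 | step 4 | ethyl (Z)-3-[2,3-dimethoxy-5-(tosyloxy)phenoxy]-3-(2,3,4-trimethoxyphenyl)prop-2-enoate | CCOC(=O)/C=C(\Oc1cc(OS(=O)(=O)c2ccc(C)cc2)cc(OC)c1OC)c1ccc(OC)c(OC)c1OC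
F7 | step 6 | methyl (Z)-3-(2,3,5-trimethoxyphenoxy)-3-(2,3,4-trimethoxyphenyl)prop-2-enoate | COC(=O)/C=C(\Oc1cc(OC)cc(OC)c1OC)c1ccc(OC)c(OC)c1OC
F8 | step 6 | (Z)-3-(2,3,5-trimethoxyphenoxy)-3-(2,3,4-trimethoxyphenyl)prop-2-enoic acid | OC(=O)/C=C(\Oc1cc(OC)cc(OC)c1OC)c1ccc(OC)c(OC)c1OC
F9 | step 6 | (Z)-3-(2,3,5-trimethoxyphenoxy)-3-(2,3,4-trimethoxyphenyl)prop-2-enoyl chloride | ClC(=O)/C=C(\Oc1cc(OC)cc(OC)c1OC)c1ccc(OC)c(OC)c1OC
F10 | step 6 | 5,7,8-trimethoxy-2-(2,3,4-trimethoxyphenyl)-4H-chromen-4-one | COc1ccc(-c2cc(=O)c3c(OC)cc(OC)c(OC)c3o2)c(OC)c1OC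
F11 | step 3 | ethyl (Z)-3-iodo-3-(2,3,4-trimethoxyphenyl)prop-2-enoate | CCOC(=O)/C=C(\I)c1ccc(OC)c(OC)c1OC
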